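**Retrosynthetic overview**
- Last bond: the C4–O–CH2 ether. It comes from Mitsunobu coupling of 4-hydroxy-5-methylcoumarin with the finished (2E,4R)-4-acetoxy allylic alcohol side chain.
- Side chain: the prenyl terminus comes from a terminal allyl group by cross metathesis. The key C–C bond (C4'–C5') comes from asymmetric allylboration of (E)-4-silyloxy-2-methylbut-2-enal, which sets the only stereocentre (R).
- The E-trisubstituted enal comes from silyloxyacetaldehyde by Wittig olefination, ester reduction and allylic oxidation.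
- Rings: the benzene ring (ring A) is bought with the acetophenone. The pyranone (ring B) is the only ring made, by Claisen condensation with diethyl carbonate and lactonisation, before the coupling.

The target is read from the SMILES as the 4-O-[(2E,4R)-4-acetoxygeranyl] ether of 4-hydroxy-5-methylcoumarin.

Assumption: (tert-butyldimethylsilyloxy)acetaldehyde and 1-(2-hydroxy-6-methylphenyl)ethanone are bought as catalogue chemicals.

**Step 1**
Reactants: 1 (tert-butyldimethylsilyloxy)acetaldehyde; 2 ethyl 2-(triphenylphosphoranylidene)propanoate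
Product: 3 ethyl (2E)-4-[(tert-butyldimethylsilyl)oxy]-2-methylbut-2-enoate
Conditions: 2 (1.2 equiv), CH2Cl2, 0 °C to rt, 12 h
Reagents that add atoms: ethyl 2-(triphenylphosphoranylidene)propanoate 2, CCOC(=O)C(C)=P(c1ccccc1)(c1ccccc1)c1ccccc1
Why: Wittig olefination with a stabilised, α-branched ylide gives the E-trisubstituted enoate (about 95:5), and the trace of Z isomer is removed on silica.

**Step 2**
Reactants: 3 ethyl (2E)-4-[(tert-butyldimethylsilyl)oxy]-2-methylbut-2-enoate
Product: 4 (2E)-4-[(tert-butyldimethylsilyl)oxy]-2-methylbut-2-en-1-ol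
Conditions: iBu2AlH (2.3 equiv), CH2Cl2, −78 to 0 °C; aq. potassium sodium tartrate
Reagents that add atoms: none
Why: 1,2-reduction of the conjugated ester by iBu2AlH gives the allylic alcohol without touching the alkene geometry or the silyl ether.

**Step 3**
Reactants: 4 (2E)-4-[(tert-butyldimethylsilyl)oxy]-2-methylbut-2-en-1-ol
Product: 5 (2E)-4-[(tert-butyldimethylsilyl)oxy]-2-methylbut-2-enal
Conditions: activated MnO2 (15 equiv), CH2Cl2, rt, 6 h
Reagents that add atoms: none
Why: Heterogeneous MnO2 oxidation is selective for allylic alcohols, stops at the aldehyde and does not isomerise the E alkene.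

**Step 4 (key C–C bond)**
Reactants: 5 (2E)-4-[(tert-butyldimethylsilyl)oxy]-2-methylbut-2-enal; 6 allylmagnesium bromide
Product: 8 (4R,5E)-7-[(tert-butyldimethylsilyl)oxy]-5-methylhepta-1,5-dien-4-ol, via borinate ester 7 (not isolated)
Conditions: (+)-Ipc2BOMe (1.3 equiv), 6 (1.25 equiv), Et2O, 0 °C to rt, 1 h; pentane, Mg(OMe)Br filtered off under Ar; 5, Et2O, −100 °C, 1 h; then 3 M NaOH, 30% H2O2, rt, 4 h
Reagents that add atoms: allylmagnesium bromide 6, C=CC[Mg]Br; (+)-B-methoxydiisopinocampheylborane, from (−)-α-pinene, COB([C@H]1C[C@H]2C[C@@H]([C@@H]1C)C2(C)C)[C@H]1C[C@H]2C[C@@H]([C@@H]1C)C2(C)C (its Ipc2B unit stands in 7 only)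
Why: In this Brown asymmetric allylboration (carbonyl allylation) a closed chair transition state lets the Ipc ligands of the (−)-α-pinene series deliver the allyl group to the Re face of the α-methyl enal, giving the 4R alcohol by clean 1,2-addition (expected 95% ee or better).

**Step 5**
Reactants: 8 (4R,5E)-7-[(tert-butyldimethylsilyl)oxy]-5-methylhepta-1,5-dien-4-ol; 9 2-methylbut-2-ene
Product: 10 (2E,4R)-1-[(tert-butyldimethylsilyl)oxy]-3,7-dimethylocta-2,6-dien-4-ol
Conditions: second-generation Grubbs catalyst (H2IMes)(PCy3)Cl2Ru=CHPh (4 mol %), 9/CH2Cl2 (1:1), sealed flask, 40 °C, 12 h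
Reagents that add atoms: 2-methylbut-2-ene 9, CC=C(C)C
Why: In this olefin cross metathesis only the terminal alkene engages the catalyst, because the hindered trisubstituted alkene is inert and ring closure would need a cyclobutene, so excess 9 drives conversion to the prenyl terminus and leaves the stereocentre untouched.

**Step 6**
Reactants: 10 (2E,4R)-1-[(tert-butyldimethylsilyl)oxy]-3,7-dimethylocta-2,6-dien-4-ol; 11 acetic anhydride
Product: 12 (2E,4R)-1-[(tert-butyldimethylsilyl)oxy]-3,7-dimethylocta-2,6-dien-4-yl acetate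
Conditions: 11 (2 equiv), pyridine, DMAP (10 mol %), CH2Cl2, 0 °C to rt
Reagents that add atoms: acetic anhydride 11, CC(=O)OC(C)=O
Why: DMAP-catalysed O-acylation takes place at oxygen only, so the C–O bond and the R configuration are retained.

**Step 7**
Reactants: 12 (2E,4R)-1-[(tert-butyldimethylsilyl)oxy]-3,7-dimethylocta-2,6-dien-4-yl acetate
Product: 13 (2E,4R)-1-hydroxy-3,7-dimethylocta-2,6-dien-4-yl acetate
Conditions: HF·pyridine, pyridine, THF, 0 °C to rt
Reagents that add atoms: none
Why: Buffered fluoride desilylation frees the primary alcohol without ionising the allylic acetate, and acetyl migration across the E alkene is geometrically impossible.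

**Step 8**
Reactants: 14 1-(2-hydroxy-6-methylphenyl)ethan-1-one; 15 diethyl carbonate
Product: 17 4-hydroxy-5-methyl-2H-chromen-2-one, via beta-keto ester 16 (not isolated)
Conditions: NaH (3.5 equiv), 15 (3 equiv), toluene, 110 °C, 4 h; then H2O, 2 M HCl to pH 2, filter
Reagents that add atoms: diethyl carbonate 15, CCOC(=O)OCC
Why: Crossed Claisen condensation of the methyl ketone enolate with non-enolisable diethyl carbonate gives 16, whose phenoxide lactonises at once to ring B, and irreversible deprotonation of the acidic product drives the sequence.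

**Step 9**
Reactants: 13 (2E,4R)-1-hydroxy-3,7-dimethylocta-2,6-dien-4-yl acetate; 17 4-hydroxy-5-methyl-2H-chromen-2-one
Product: 19 (2E,4R)-3,7-dimethyl-1-[(5-methyl-2-oxo-2H-chromen-4-yl)oxy]octa-2,6-dien-4-yl acetate, via alkoxyphosphonium coumarinate 18 (not isolated)
Conditions: 17 (1.2 equiv), PPh3 (1.5 equiv), DIAD (1.5 equiv), THF, 0 °C to rt, 3 h; work-up below 40 °C
Reagents that add atoms: triphenylphosphine, c1ccc(cc1)P(c1ccccc1)c1ccccc1 (its atoms stand in 18 only)
Why: In this Mitsunobu etherification the acidic vinylogous acid (pKa about 4) attacks the primary allylic alkoxyphosphonium carbon through O-4 by SN2, remote from the stereocentre, under neutral cold conditions that spare the acetate and avoid Claisen rearrangement of the allyl ether.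

**Compound list**
1 | (tert-butyldimethylsilyloxy)acetaldehyde | O=CCO[Si](C)(C)C(C)(C)C | starting material
2 | ethyl 2-(triphenylphosphoranylidene)propanoate | CCOC(=O)C(C)=P(c1ccccc1)(c1ccccc1)c1ccccc1 | starting material
3 | ethyl (2E)-4-[(tert-butyldimethylsilyl)oxy]-2-methylbut-2-enoate | CCOC(=O)/C(C)=C/CO[Si](C)(C)C(C)(C)C | intermediate
4 | (2E)-4-[(tert-butyldimethylsilyl)oxy]-2-methylbut-2-en-1-ol | OC/C(C)=C/CO[Si](C)(C)C(C)(C)C | intermediate
5 | (2E)-4-[(tert-butyldimethylsilyl)oxy]-2-methylbut-2-enal | O=C/C(C)=C/CO[Si](C)(C)C(C)(C)C | intermediate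
6 | allylmagnesium bromide | C=CC[Mg]Br | starting material
7 | diisopinocampheylborinate ester of 8 (not isolated) | B(O[C@H](CC=C)/C(C)=C/CO[Si](C)(C)C(C)(C)C)([C@H]1C[C@H]2C[C@@H]([C@@H]1C)C2(C)C)[C@H]1C[C@H]2C[C@@H]([C@@H]1C)C2(C)C | intermediate
8 | (4R,5E)-7-[(tert-butyldimethylsilyl)oxy]-5-methylhepta-1,5-dien-4-ol | O[C@H](CC=C)/C(C)=C/CO[Si](C)(C)C(C)(C)C | intermediate
9 | 2-methylbut-2-ene | CC=C(C)C | starting material
10 | (2E,4R)-1-[(tert-butyldimethylsilyl)oxy]-3,7-dimethylocta-2,6-dien-4-ol | O[C@H](CC=C(C)C)/C(C)=C/CO[Si](C)(C)C(C)(C)C | intermediate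
11 | acetic anhydride | CC(=O)OC(C)=O | starting material
12 | (2E,4R)-1-[(tert-butyldimethylsilyl)oxy]-3,7-dimethylocta-2,6-dien-4-yl acetate | CC(=O)O[C@H](CC=C(C)C)/C(C)=C/CO[Si](C)(C)C(C)(C)C | intermediate
13 | (2E,4R)-1-hydroxy-3,7-dimethylocta-2,6-dien-4-yl acetate | CC(=O)O[C@H](CC=C(C)C)/C(C)=C/CO | intermediate
14 | 1-(2-hydroxy-6-methylphenyl)ethan-1-one | CC(=O)c1c(C)cccc1O | starting material
15 | diethyl carbonate | CCOC(=O)OCC | starting material
16 | ethyl 3-(2-hydroxy-6-methylphenyl)-3-oxopropanoate (not isolated) | CCOC(=O)CC(=O)c1c(C)cccc1O | intermediate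
17 | 4-hydroxy-5-methyl-2H-chromen-2-one | Cc1cccc2oc(=O)cc(O)c12 | intermediate
18 | {[(2E,4R)-4-acetoxy-3,7-dimethylocta-2,6-dien-1-yl]oxy}triphenylphosphonium 5-methyl-2-oxo-2H-chromen-4-olate (not isolated) | CC(=O)O[C@H](CC=C(C)C)/C(C)=C/CO[P+](c1ccccc1)(c1ccccc1)c1ccccc1.Cc1cccc2oc(=O)cc([O-])c12 | intermediate
19 | (2E,4R)-3,7-dimethyl-1-[(5-methyl-2-oxo-2H-chromen-4-yl)oxy]octa-2,6-dien-4-yl acetate (CNP0217379.1) | CC(=O)O[C@H](CC=C(C)C)/C(C)=C/COc1cc(=O)oc2cccc(C)c12 | target

**Totals**
Total step count: 9.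
Longest linear sequence: 8 steps (steps 1 to 7, then step 9). The coumarin branch is step 8.

**Three steps most likely to fail**

Step 9. The coumarin anion is ambident, so the 2-alkoxychromone or the C-3 alkylated product can compete, and the peri methyl group crowds O-4. The fallback reverses the polarity so that the coumarin is the electrophile. It sets out from 17 and 10 and comes back at 19. Compound 17 is heated in POCl3 (110 °C) to give 4-chloro-5-methyl-2H-chromen-2-one F1. Compound 10 is desilylated with HF·pyridine to (2E,4R)-3,7-dimethylocta-2,6-diene-1,4-diol F2. The less hindered primary alkoxide of F2 (NaH, 1.0 equiv, THF, 0 °C) adds to C-4 of F1 and expels chloride by addition–elimination. This gives 4-{[(2E,4R)-4-hydroxy-3,7-dimethylocta-2,6-dien-1-yl]oxy}-5-methyl-2H-chromen-2-one F3, in which the new bond can only be at the C-4 oxygen. Acetylation of F3 with 11 (pyridine, DMAP) gives 19.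

Step 4. This step needs moisture-free handling at −100 °C, the ee has to be proven (Mosher ester of 8), and isopinocampheol runs close to 8 on silica. The fallback replaces reagent control by resolution. It sets out from 5 and comes back at 8. Reagent 6 is added directly to 5 (THF, −78 °C) to give racemic (5E)-7-[(tert-butyldimethylsilyl)oxy]-5-methylhepta-1,5-dien-4-ol F4. Sharpless kinetic resolution follows: Ti(OiPr)4, L-(+)-diisopropyl tartrate, t-BuOOH (0.6 equiv), 4 Å sieves, CH2Cl2, −20 °C. It epoxidises the allylic alkene of the S enantiomer only, giving (1S)-1-[(2S,3S)-3-{[(tert-butyldimethylsilyl)oxy]methyl}-2-methyloxiran-2-yl]but-3-en-1-ol F5. The unreacted R alcohol 8 is recovered by chromatography (at most 50%, above 98% ee at about 55% conversion). The same treatment can raise the ee of material from step 4.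

Step 5. The volatile partner can escape, conversion can stall at the crotyl stage, or ruthenium hydrides can shift the terminal alkene. The fallback replaces metathesis by cleavage and olefination. It sets out from 8 and comes back at 10.
- Compound 8 is silylated (Et3SiCl, imidazole, CH2Cl2) to (4R,5E)-7-[(tert-butyldimethylsilyl)oxy]-5-methyl-4-[(triethylsilyl)oxy]hepta-1,5-diene F6.
- The unhindered terminal alkene alone is cleaved with OsO4 (2 mol %), NaIO4 and 2,6-lutidine in dioxane–H2O. The trisubstituted alkene is shielded and deactivated by its two allylic silyloxy groups. The product is (3R,4E)-6-[(tert-butyldimethylsilyl)oxy]-4-methyl-3-[(triethylsilyl)oxy]hex-4-enal F7.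
- Wittig olefination with Ph3P=C(CH3)2 (isopropyltriphenylphosphonium iodide, n-BuLi, THF, −78 to 0 °C) gives (2E,4R)-1-[(tert-butyldimethylsilyl)oxy]-3,7-dimethyl-4-[(triethylsilyl)oxy]octa-2,6-diene F8.
- PPTS in MeOH at 0 °C removes only the triethylsilyl group and gives 10.

**Further compounds**
F1 | step 9 | 4-chloro-5-methyl-2H-chromen-2-one | Cc1cccc2oc(=O)cc(Cl)c12
F2 | step 9 | (2E,4R)-3,7-dimethylocta-2,6-diene-1,4-diol | O[C@H](CC=C(C)C)/C(C)=C/CO
F3 | step 9 | 4-{[(2E,4R)-4-hydroxy-3,7-dimethylocta-2,6-dien-1-yl]oxy}-5-methyl-2H-chromen-2-one | O[C@H](CC=C(C)C)/C(C)=C/COc1cc(=O)oc2cccc(C)c12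
F4 | step 4 | racemic (5E)-7-[(tert-butyldimethylsilyl)oxy]-5-methylhepta-1,5-dien-4-ol | OC(CC=C)/C(C)=C/CO[Si](C)(C)C(C)(C)C
F5 | step 4 | (1S)-1-[(2S,3S)-3-{[(tert-butyldimethylsilyl)oxy]methyl}-2-methyloxiran-2-yl]but-3-en-1-ol | CC(C)(C)[Si](C)(C)OC[C@@H]1O[C@@]1(C)[C@@H](O)CC=C
F6 | step 5 | (4R,5E)-7-[(tert-butyldimethylsilyl)oxy]-5-methyl-4-[(triethylsilyl)oxy]hepta-1,5-diene | CC[Si](CC)(CC)O[C@H](CC=C)/C(C)=C/CO[Si](C)(C)C(C)(C)C
F7 | step 5 | (3R,4E)-6-[(tert-butyldimethylsilyl)oxy]-4-methyl-3-[(triethylsilyl)oxy]hex-4-enal | CC[Si](CC)(CC)O[C@H](CC=O)/C(C)=C/CO[Si](C)(C)C(C)(C)C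
F8 | step 5 | (2E,4R)-1-[(tert-butyldimethylsilyl)oxy]-3,7-dimethyl-4-[(triethylsilyl)oxy]octa-2,6-diene | CC[Si](CC)(CC)O[C@H](CC=C(C)C)/C(C)=C/CO[Si](C)(C)C(C)(C)C
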